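**Assumption:** the target has no stereocentre, stereogenic axis or stereogenic double bond, so it is achiral and there is no enantiomer to select. Diones 4 and 12 are used as diastereomer/tautomer mixtures, because all their sp3 centres are erased on aromatisation.

## Retrosynthetic overview
1. The endgame frees the B-ring acid (allyl ester, Pd(0)) and the benzylic alcohol (TBS ether). The depside C(=O)–O bond is cut into A-ring acid 22 and the 4-OH of B-ring allyl ester 8.
2. The B ring is formed first. Arene 6 comes from dione 4, made by intermolecular Michael addition of dimethyl malonate to (E)-hex-4-en-3-one and Claisen (Dieckmann) closure.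
3. The A ring is formed second. Methyl orsellinate 15 comes from dione 12, made by intermolecular Michael addition of methyl acetoacetate to methyl crotonate and Dieckmann closure.
4. The CH2OH carbon comes from C3 formylation of 15, followed by O-methylation, reduction, saponification and silylation.

## Route

**Step 1**
Reactants: 1 dimethyl malonate; 2 (E)-hex-4-en-3-one
Product: 4 methyl 3,6-dimethyl-2,4-dioxocyclohexane-1-carboxylate, via Michael adduct 3 (not isolated)
Conditions: NaOMe (1.1 equiv), MeOH, reflux; aq. HCl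
Reagents that add atoms: none
Why: The malonate enolate adds 1,4 to the enone (intermolecular Michael addition), and the ethyl-ketone enolate then closes the six-membered ring on one ester (Claisen/Dieckmann condensation), driven by the stabilised β-dicarbonyl enolate; the new stereocentres do not matter.

**Step 2**
Reactants: 4 methyl 3,6-dimethyl-2,4-dioxocyclohexane-1-carboxylate
Product: 6 methyl 2,4-dihydroxy-3,6-dimethylbenzoate, via bromodione 5 (not isolated)
Conditions: NBS (1.0 equiv), DMF, 0 °C; then 80 °C
Reagents that add atoms: N-bromosuccinimide, O=C1CCC(=O)N1Br (its Br sits only in 5 and leaves again as HBr)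
Why: This is a halogenation–dehydrohalogenation aromatisation, in which the doubly activated C3 is brominated and warm DMF/HBr promotes loss of HBr and tautomerisation to the resorcinol.

**Step 3**
Reactants: 6 methyl 2,4-dihydroxy-3,6-dimethylbenzoate
Product: 7 2,4-dihydroxy-3,6-dimethylbenzoic acid
Conditions: conc. H2SO4, 0 °C → rt, 1 h; pour on ice
Reagents that add atoms: water, O
Why: This is an A_AC1 ester hydrolysis through the acylium ion, which suits electron-rich 2,6-disubstituted benzoates and avoids the hot alkali that would decarboxylate the product.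

**Step 4**
Reactants: 7 2,4-dihydroxy-3,6-dimethylbenzoic acid
Product: 8 allyl 2,4-dihydroxy-3,6-dimethylbenzoate
Conditions: allyl bromide (1.1 equiv), KHCO3, DMF, rt
Reagents that add atoms: allyl bromide, C=CCBr
Why: This is an SN2 alkylation of the carboxylate, and bicarbonate is too weak a base to ionise the phenols, so only the ester forms.

**Step 5**
Reactants: 9 methyl acetoacetate; 10 methyl (E)-but-2-enoate
Product: 12 methyl 2-methyl-4,6-dioxocyclohexane-1-carboxylate, via Michael adduct 11 (not isolated)
Conditions: NaOMe (1.1 equiv), MeOH, reflux; aq. HCl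
Reagents that add atoms: none
Why: Intermolecular Michael addition of the acetoacetate α-carbon to the crotonate is followed by Dieckmann (Claisen) closure of the acetyl methyl group onto the crotonate ester; the stereocentres do not matter.

**Step 6**
Reactants: 12 methyl 2-methyl-4,6-dioxocyclohexane-1-carboxylate
Product: 14 methyl 3,5-dibromo-2,4-dihydroxy-6-methylbenzoate, via bromodione 13 (not isolated)
Conditions: Br2 (3.2 equiv), AcOH, 15 °C → rt; pour into water, filter
Reagents that add atoms: bromine, BrBr
Why: Enol bromination and dehydrobromination aromatise the ring, and excess bromine drives the unavoidable nuclear bromination at C3 and C5 (electrophilic aromatic substitution) to a single crystalline product.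

**Step 7**
Reactants: 14 methyl 3,5-dibromo-2,4-dihydroxy-6-methylbenzoate
Product: 15 methyl 2,4-dihydroxy-6-methylbenzoate (methyl orsellinate)
Conditions: H2 (1 atm), 10% Pd/C, NaOAc (2.5 equiv), MeOH, rt
Reagents that add atoms: none
Why: Catalytic hydrogenolysis (hydrodehalogenation) cleaves both aryl C–Br bonds, the acetate buffers the HBr, and the ester and phenols are inert.

**Step 8**
Reactants: 15 methyl 2,4-dihydroxy-6-methylbenzoate
Product: 17 methyl 3-formyl-2,4-dihydroxy-6-methylbenzoate, via chloro ether 16 (not isolated)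
Conditions: TiCl4 (2.5 equiv), Cl2CHOMe (1.2 equiv), CH2Cl2, −10 °C → rt; aq. HCl
Reagents that add atoms: dichloromethyl methyl ether, COC(Cl)Cl; water, O
Why: In this Rieche formylation, Ti(IV) held by the phenolic oxygens delivers the electrophile to C3, which is ortho to both OH groups and not buttressed by the C6 methyl, and 16 hydrolyses to the doubly hydrogen-bonded aldehyde.

**Step 9**
Reactants: 17 methyl 3-formyl-2,4-dihydroxy-6-methylbenzoate
Product: 18 methyl 3-formyl-2,4-dimethoxy-6-methylbenzoate
Conditions: MeI (5 equiv), K2CO3 (4 equiv), DMF, 45 °C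
Reagents that add atoms: iodomethane, CI
Why: This is a Williamson O-methylation, where excess reagent and a dipolar solvent overcome the chelation of both phenols, and the non-enolisable aldehyde and hindered ester are unaffected.

**Step 10**
Reactants: 18 methyl 3-formyl-2,4-dimethoxy-6-methylbenzoate
Product: 19 methyl 3-(hydroxymethyl)-2,4-dimethoxy-6-methylbenzoate
Conditions: NaBH4, MeOH/THF, 0 °C; sat. NH4Cl
Reagents that add atoms: none
Why: Chemoselective borohydride reduction takes the aldehyde only, and the hindered benzoate is not touched.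

**Step 11**
Reactants: 19 methyl 3-(hydroxymethyl)-2,4-dimethoxy-6-methylbenzoate
Product: 20 3-(hydroxymethyl)-2,4-dimethoxy-6-methylbenzoic acid
Conditions: KOH, DMSO/H2O, 95 °C; cold aq. KHSO4 to pH 4
Reagents that add atoms: potassium hydroxide, [K+].[OH-]
Why: This is a forced B_AC2 saponification of a di-ortho-substituted benzoate, done at the alcohol stage where nothing is base-sensitive, and the mild cold acidification spares the electron-rich benzylic alcohol.

**Step 12**
Reactants: 20 3-(hydroxymethyl)-2,4-dimethoxy-6-methylbenzoic acid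
Product: 22 3-{[(tert-butyldimethylsilyl)oxy]methyl}-2,4-dimethoxy-6-methylbenzoic acid, via bis-silyl compound 21 (not isolated)
Conditions: TBSCl (2.5 equiv), imidazole, DMF, rt; then K2CO3, MeOH/THF/H2O, rt; cold aq. KHSO4 to pH 4
Reagents that add atoms: tert-butyldimethylsilyl chloride, CC(C)(C)[Si](C)(C)Cl
Why: Exhaustive silylation is followed by selective solvolysis of the much more labile silyl ester, which leaves the primary silyl ether in place.

**Step 13**
Reactants: 22 3-{[(tert-butyldimethylsilyl)oxy]methyl}-2,4-dimethoxy-6-methylbenzoic acid; 8 allyl 2,4-dihydroxy-3,6-dimethylbenzoate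
Product: 24 allyl 4-{[3-({[tert-butyl(dimethyl)silyl]oxy}methyl)-2,4-dimethoxy-6-methylbenzoyl]oxy}-2-hydroxy-3,6-dimethylbenzoate, via acid chloride 23 (not isolated)
Conditions: 1-chloro-N,N,2-trimethylprop-1-en-1-amine, CH2Cl2, 0 °C → rt; then 8 (1.1 equiv), Et3N, DMAP (cat.), 0 °C → rt
Reagents that add atoms: 1-chloro-N,N,2-trimethylprop-1-en-1-amine, CC(C)=C(Cl)N(C)C (gives only the Cl of 23; nothing of it stays in 24)
Why: The acid chloride forms under neutral conditions with no HCl, so the silyl ether survives, and DMAP-catalysed acylation takes the free and more acidic 4-OH, because the 2-OH is tied up in a hydrogen bond to the ester.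

**Step 14**
Reactants: 24 silyl-protected depside allyl ester
Product: 25 allyl 2-hydroxy-4-{[3-(hydroxymethyl)-2,4-dimethoxy-6-methylbenzoyl]oxy}-3,6-dimethylbenzoate
Conditions: TBAF/AcOH (1:1, 1.5 equiv), THF, 0 °C → rt
Reagents that add atoms: none
Why: In this fluoride-induced desilylation, the acetic acid buffer keeps the medium non-basic and non-acidic, so the aryl ester, the allyl ester and the ionisable benzylic alcohol all survive.

**Step 15**
Reactants: 25 allyl 2-hydroxy-4-{[3-(hydroxymethyl)-2,4-dimethoxy-6-methylbenzoyl]oxy}-3,6-dimethylbenzoate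
Product: 26 2-hydroxy-4-{[3-(hydroxymethyl)-2,4-dimethoxy-6-methylbenzoyl]oxy}-3,6-dimethylbenzoic acid (target)
Conditions: Pd(PPh3)4 (5 mol %), morpholine (3 equiv), THF, rt; cold dilute KHSO4 wash
Reagents that add atoms: none
Why: Tsuji–Trost deallylation transfers the allyl group to morpholine under neutral conditions at room temperature, which avoids both hydrogenolysis of the benzylic alcohol and decarboxylation, and the di-ortho-substituted depside ester resists aminolysis.

## Compound list
1 | dimethyl malonate | COC(=O)CC(=O)OC | starting material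
2 | (E)-hex-4-en-3-one | CCC(=O)/C=C/C | starting material
3 | dimethyl 2-(4-oxohexan-2-yl)propanedioate (Michael adduct, not isolated) | CCC(=O)CC(C)C(C(=O)OC)C(=O)OC | intermediate
4 | methyl 3,6-dimethyl-2,4-dioxocyclohexane-1-carboxylate (isomer/tautomer mixture) | COC(=O)C1C(C)CC(=O)C(C)C1=O | intermediate
5 | methyl 3-bromo-3,6-dimethyl-2,4-dioxocyclohexane-1-carboxylate (not isolated) | COC(=O)C1C(C)CC(=O)C(C)(Br)C1=O | intermediate
6 | methyl 2,4-dihydroxy-3,6-dimethylbenzoate | COC(=O)c1c(C)cc(O)c(C)c1O | intermediate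
7 | 2,4-dihydroxy-3,6-dimethylbenzoic acid | O=C(O)c1c(C)cc(O)c(C)c1O | intermediate
8 | allyl 2,4-dihydroxy-3,6-dimethylbenzoate | C=CCOC(=O)c1c(C)cc(O)c(C)c1O | intermediate
9 | methyl acetoacetate | CC(=O)CC(=O)OC | starting material
10 | methyl (E)-but-2-enoate (methyl crotonate) | C/C=C/C(=O)OC | starting material
11 | dimethyl 2-acetyl-3-methylpentanedioate (Michael adduct, not isolated) | COC(=O)CC(C)C(C(C)=O)C(=O)OC | intermediate
12 | methyl 2-methyl-4,6-dioxocyclohexane-1-carboxylate (isomer/tautomer mixture) | COC(=O)C1C(C)CC(=O)CC1=O | intermediate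
13 | methyl 3-bromo-6-methyl-2,4-dioxocyclohexane-1-carboxylate (first-formed bromodione, not isolated) | COC(=O)C1C(C)CC(=O)C(Br)C1=O | intermediate
14 | methyl 3,5-dibromo-2,4-dihydroxy-6-methylbenzoate | COC(=O)c1c(C)c(Br)c(O)c(Br)c1O | intermediate
15 | methyl 2,4-dihydroxy-6-methylbenzoate (methyl orsellinate) | COC(=O)c1c(C)cc(O)cc1O | intermediate
16 | methyl 3-[chloro(methoxy)methyl]-2,4-dihydroxy-6-methylbenzoate (not isolated) | COC(=O)c1c(C)cc(O)c(C(Cl)OC)c1O | intermediate
17 | methyl 3-formyl-2,4-dihydroxy-6-methylbenzoate | COC(=O)c1c(C)cc(O)c(C=O)c1O | intermediate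
18 | methyl 3-formyl-2,4-dimethoxy-6-methylbenzoate | COC(=O)c1c(C)cc(OC)c(C=O)c1OC | intermediate
19 | methyl 3-(hydroxymethyl)-2,4-dimethoxy-6-methylbenzoate | COC(=O)c1c(C)cc(OC)c(CO)c1OC | intermediate
20 | 3-(hydroxymethyl)-2,4-dimethoxy-6-methylbenzoic acid | O=C(O)c1c(C)cc(OC)c(CO)c1OC | intermediate
21 | tert-butyldimethylsilyl 3-{[(tert-butyldimethylsilyl)oxy]methyl}-2,4-dimethoxy-6-methylbenzoate (not isolated) | Cc1cc(OC)c(CO[Si](C)(C)C(C)(C)C)c(OC)c1C(=O)O[Si](C)(C)C(C)(C)C | intermediate
22 | 3-{[(tert-butyldimethylsilyl)oxy]methyl}-2,4-dimethoxy-6-methylbenzoic acid | Cc1cc(OC)c(CO[Si](C)(C)C(C)(C)C)c(OC)c1C(=O)O | intermediate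
23 | 3-{[(tert-butyldimethylsilyl)oxy]methyl}-2,4-dimethoxy-6-methylbenzoyl chloride (not isolated) | Cc1cc(OC)c(CO[Si](C)(C)C(C)(C)C)c(OC)c1C(=O)Cl | intermediate
24 | allyl 4-{[3-({[tert-butyl(dimethyl)silyl]oxy}methyl)-2,4-dimethoxy-6-methylbenzoyl]oxy}-2-hydroxy-3,6-dimethylbenzoate | C=CCOC(=O)c1c(C)cc(OC(=O)c2c(C)cc(OC)c(CO[Si](C)(C)C(C)(C)C)c2OC)c(C)c1O | intermediate
25 | allyl 2-hydroxy-4-{[3-(hydroxymethyl)-2,4-dimethoxy-6-methylbenzoyl]oxy}-3,6-dimethylbenzoate | C=CCOC(=O)c1c(C)cc(OC(=O)c2c(C)cc(OC)c(CO)c2OC)c(C)c1O | intermediate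
26 | 2-hydroxy-4-{[3-(hydroxymethyl)-2,4-dimethoxy-6-methylbenzoyl]oxy}-3,6-dimethylbenzoic acid (achiral) | COc1cc(C)c(C(=O)Oc2cc(C)c(C(=O)O)c(O)c2C)c(OC)c1CO | target

## Step count and risks
Total steps: 15. Longest linear sequence: 11 (steps 5–15). The B-ring branch (steps 1–4) joins at step 13.

**Step 8 (regiochemistry of the formylation; some 5-formyl isomer may form and must be separated).** The fallback sets out from 15 and comes back at 22.
- Saponify and decarboxylate 15 (aq. NaOH, reflux; then HCl, warm) through orsellinic acid F1 to orcinol F2.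
- Methylate (Me2SO4, K2CO3, acetone) to 3,5-dimethoxytoluene F3, which can also be bought cheaply.
- Directed ortho-lithiation between the two methoxy groups (n-BuLi, THF, 0 °C → rt) gives (2,6-dimethoxy-4-methylphenyl)lithium F4, and a DMF quench gives 2,6-dimethoxy-4-methylbenzaldehyde F5.
- NaBH4 gives (2,6-dimethoxy-4-methylphenyl)methanol F6, and TBSCl/imidazole gives the silyl ether F7.
- NBS in MeCN at 0 °C gives the monobromide F8. The two open ring positions are equivalent, so only one isomer is possible.
- Br/Li exchange (n-BuLi, THF, −78 °C) gives the aryllithium F9, which is carboxylated with CO2 to 22.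

**Step 13 (esterification of a di-ortho-substituted acid that carries an acid-labile silyl ether).** The fallback sets out from 20 and comes back at 25.
- Oxidise 20 with IBX (DMSO, rt) to 3-formyl-2,4-dimethoxy-6-methylbenzoic acid F10, in which the aldehyde acts as an acid-proof mask of the CH2OH group.
- Activate F10 with trifluoroacetic anhydride in toluene at rt as the mixed trifluoroacetic anhydride F11. This is an acylium-type acylation, which is insensitive to ortho substituents.
- F11 acylates the 4-OH of 8 to give the formyl depside allyl ester F12.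
- NaBH4 (THF/MeOH, −10 °C) reduces only the aldehyde of F12 to give 25.

**Step 3 (hydrolysis to an acid that is prone to sulfonation and decarboxylation).** The fallback sets out from 2 and comes back at 8.
- Run the same Michael/Claisen annulation with commercial diallyl malonate (C=CCOC(=O)CC(=O)OCC=C; NaH, allyl alcohol/THF, reflux).
- This goes through the diallyl Michael adduct F13 to allyl 3,6-dimethyl-2,4-dioxocyclohexane-1-carboxylate F14.
- Aromatise F14 with NBS (1.0 equiv) in DMF, 0 → 80 °C, via the allyl bromodione F15 to give 8. The free acid 7 is then never handled.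

## Further compounds
F1 | step 8 | orsellinic acid (2,4-dihydroxy-6-methylbenzoic acid) | Cc1cc(O)cc(O)c1C(=O)O
F2 | step 8 | orcinol (5-methylbenzene-1,3-diol) | Cc1cc(O)cc(O)c1
F3 | step 8 | 3,5-dimethoxytoluene | Cc1cc(OC)cc(OC)c1
F4 | step 8 | (2,6-dimethoxy-4-methylphenyl)lithium | [Li]c1c(OC)cc(C)cc1OC
F5 | step 8 | 2,6-dimethoxy-4-methylbenzaldehyde | Cc1cc(OC)c(C=O)c(OC)c1
F6 | step 8 | (2,6-dimethoxy-4-methylphenyl)methanol | Cc1cc(OC)c(CO)c(OC)c1
F7 | step 8 | tert-butyl[(2,6-dimethoxy-4-methylphenyl)methoxy]dimethylsilane | Cc1cc(OC)c(CO[Si](C)(C)C(C)(C)C)c(OC)c1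
F8 | step 8 | [(3-bromo-2,6-dimethoxy-4-methylphenyl)methoxy](tert-butyl)dimethylsilane | Cc1cc(OC)c(CO[Si](C)(C)C(C)(C)C)c(OC)c1Br
F9 | step 8 | [3-({[tert-butyl(dimethyl)silyl]oxy}methyl)-2,4-dimethoxy-6-methylphenyl]lithium | [Li]c1c(C)cc(OC)c(CO[Si](C)(C)C(C)(C)C)c1OC
F10 | step 13 | 3-formyl-2,4-dimethoxy-6-methylbenzoic acid | Cc1cc(OC)c(C=O)c(OC)c1C(=O)O
F11 | step 13 | 3-formyl-2,4-dimethoxy-6-methylbenzoic trifluoroacetic anhydride | Cc1cc(OC)c(C=O)c(OC)c1C(=O)OC(=O)C(F)(F)F
F12 | step 13 | allyl 4-[(3-formyl-2,4-dimethoxy-6-methylbenzoyl)oxy]-2-hydroxy-3,6-dimethylbenzoate | C=CCOC(=O)c1c(C)cc(OC(=O)c2c(C)cc(OC)c(C=O)c2OC)c(C)c1O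
F13 | step 3 | diallyl 2-(4-oxohexan-2-yl)propanedioate | CCC(=O)CC(C)C(C(=O)OCC=C)C(=O)OCC=C
F14 | step 3 | allyl 3,6-dimethyl-2,4-dioxocyclohexane-1-carboxylate | C=CCOC(=O)C1C(C)CC(=O)C(C)C1=O
F15 | step 3 | allyl 3-bromo-3,6-dimethyl-2,4-dioxocyclohexane-1-carboxylate | C=CCOC(=O)C1C(C)CC(=O)C(C)(Br)C1=O
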